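**Retrosynthetic overview**
- The C4–C5 bond of the dienoic acid is cut by a Heck disconnection to (Z)-3-iodobut-2-enoic acid and a ring vinyl carbinol; the 4'-ketone is released from a dioxolane at the very end.
- The glutarate hemiester is cut to the ring neopentyl primary alcohol and prochiral 3-hydroxy-3-methylglutaric anhydride (catalyst-controlled opening sets the glutarate carbinol); the diacid comes from ethyl acetate and two allyl units.
- The vinyl diol comes from ester reduction and chelation-controlled vinyl addition to the ring ketone, so C1' is set from C6'.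
- The keto ester ketal comes from γ-oxidation and selective ketalisation of a cyclohexenone β-keto ester.
- The only carbocycle is formed first, by one-carbon ring expansion of 2-methylcyclopent-2-enone with methyl 2-diazopropanoate, which also sets the quaternary C6'; the dioxolane is the only other ring and is temporary.

Assumption: (Z)-3-iodobut-2-enoic acid and the vinyl- and allylmagnesium bromide solutions are bought.
Assumption: the ligand enantiomer and the thiourea pseudo-enantiomer that give the drawn sense of induction in steps 2 and 9 are chosen by trial.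

**Step 1**
Reactants: 1 methyl L-alaninate hydrochloride
Product: 2 methyl 2-diazopropanoate
Conditions: isopentyl nitrite (1.2 equiv), Et3N (1.0 equiv), AcOH (0.3 equiv), CHCl3, reflux, 20 min; used as a CH2Cl2 solution
Reagents that add atoms: isopentyl nitrite, CC(C)CCON=O
Why: Diazotisation of an α-amino ester, in which the ester-stabilised diazonium ion loses its α-proton faster than N2 (the alanine stereocentre is erased and is not needed).

**Step 2**
Reactants: 2 methyl 2-diazopropanoate; 3 2-methylcyclopent-2-en-1-one
Product: 4 methyl (1R)-1,3-dimethyl-2-oxocyclohex-3-ene-1-carboxylate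
Conditions: Sc(OTf)3 (10 mol%), chiral N,N'-dioxide PiPr2 (pipecolic acid-derived bis(2,6-diisopropylanilide), C3 linker; 12 mol%) of the enantiomeric series that gives the 1R keto ester, 2 (1.5 equiv, slow addition), CH2Cl2, 0 °C
Reagents that add atoms: none
Why: Proposed new method: enantioselective Tiffeneau–Demjanov-type one-carbon ring expansion of a cycloalkenone with an α-alkyl-α-diazo ester; the scandium-bound enone carbonyl is attacked by the diazo carbon from the face left open by the ligand, and in the diazonium alkoxide the saturated C5 methylene shifts anti to the departing N2 (its shift, unlike a vinyl shift, lets the re-forming carbonyl stay conjugated with the alkene), so the six-membered ring, the ester carbon and the quaternary R centre arise together; the closest known reactions are chiral N,N'-dioxide–Sc(OTf)3 homologations of ketones with α-alkyl-α-diazo esters and BF3-promoted diazoacetate ring expansions of cycloalkenones, neither shown for a disubstituted diazo ester on an enone.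

**Step 3**
Reactants: 4 methyl (1R)-1,3-dimethyl-2-oxocyclohex-3-ene-1-carboxylate
Product: 5 methyl (1R)-1,3-dimethyl-2,5-dioxocyclohex-3-ene-1-carboxylate
Conditions: Pd(OH)2/C (5 mol%), t-BuOOH (5 equiv), K2CO3 (0.25 equiv), CH2Cl2, 4 °C to rt
Reagents that add atoms: tert-butyl hydroperoxide, CC(C)(C)OO
Why: Peroxyl-radical γ-C–H oxidation of an α,β-enone to the 1,4-enedione (Pd(OH)2/C–TBHP enone oxidation); C5 is the only γ-methylene and the quaternary centre has no acidic hydrogen, so it is untouched.

**Step 4**
Reactants: 5 methyl (1R)-1,3-dimethyl-2,5-dioxocyclohex-3-ene-1-carboxylate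
Product: 6 methyl (7R)-7,9-dimethyl-8-oxo-1,4-dioxaspiro[4.5]dec-9-ene-7-carboxylate
Conditions: ethylene glycol (3 equiv), p-TsOH·H2O (5 mol%), benzene, reflux, Dean–Stark
Reagents that add atoms: ethylene glycol, OCCO
Why: Acid-catalysed ketalisation takes the unhindered C5 carbonyl rather than the C2 carbonyl flanked by the quaternary carbon and the methyl-bearing alkene carbon, as with ketoisophorone.

**Step 5**
Reactants: 6 methyl (7R)-7,9-dimethyl-8-oxo-1,4-dioxaspiro[4.5]dec-9-ene-7-carboxylate; 7 vinylmagnesium bromide
Product: 8 methyl (7R,8R)-8-ethenyl-8-hydroxy-7,9-dimethyl-1,4-dioxaspiro[4.5]dec-9-ene-7-carboxylate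
Conditions: MgBr2·OEt2 (2 equiv), CH2Cl2, −78 °C; then 7 (3 equiv, THF), −78 to −30 °C; H2O quench
Reagents that add atoms: none
Why: Chelation-controlled Grignard 1,2-addition, in which magnesium bridges the ketone and ester carbonyls, holding the ester in the carbonyl plane and the C7 methyl pseudo-axial, so vinyl enters anti to the methyl (cis to the ester) and sets the 8R carbinol; the ketone has no enolisable hydrogen and the ester reacts more slowly.

**Step 6**
Reactants: 8 methyl (7R,8R)-8-ethenyl-8-hydroxy-7,9-dimethyl-1,4-dioxaspiro[4.5]dec-9-ene-7-carboxylate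
Product: 9 (7S,8R)-8-ethenyl-7-(hydroxymethyl)-7,9-dimethyl-1,4-dioxaspiro[4.5]dec-9-en-8-ol
Conditions: LiAlH4 (1.5 equiv), THF, 0 °C to rt; Fieser work-up
Reagents that add atoms: none
Why: Hydride reduction of the ester to the neopentyl primary alcohol; ketal, alkenes and tertiary alkoxide are inert and no stereocentre is touched (the C7 descriptor changes from R to S by priority only).

**Step 7**
Reactants: 10 ethyl acetate; 11 allylmagnesium bromide
Product: 12 4-methylhepta-1,6-dien-4-ol
Conditions: 11 (2.2 equiv), Et2O, 0 °C to rt; H2O quench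
Reagents that add atoms: none
Why: Double Grignard addition to an ester gives the symmetric, achiral tertiary carbinol.

**Step 8**
Reactants: 12 4-methylhepta-1,6-dien-4-ol
Product: 13 3-hydroxy-3-methylpentanedioic acid
Conditions: O3, EtOAc/AcOH, −20 °C; then 30% H2O2, HCO2H, 60 °C
Reagents that add atoms: ozone, [O-][O+]=O; hydrogen peroxide, OO
Why: Ozonolysis with oxidative work-up turns both allyl arms into CH2CO2H (the classical route to this diacid); the product is achiral.

**Step 9**
Reactants: 9 (7S,8R)-8-ethenyl-7-(hydroxymethyl)-7,9-dimethyl-1,4-dioxaspiro[4.5]dec-9-en-8-ol; 13 3-hydroxy-3-methylpentanedioic acid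
Product: 15 (3R)-5-{[(7S,8R)-8-ethenyl-8-hydroxy-7,9-dimethyl-1,4-dioxaspiro[4.5]dec-9-en-7-yl]methoxy}-3-hydroxy-3-methyl-5-oxopentanoic acid, via 3-hydroxy-3-methylglutaric anhydride 14 (not isolated)
Conditions: 13 (2.0 equiv), DCC (2.0 equiv), THF, rt, 2 h, filter; then 9 (1.0 equiv), quinidine- or quinine-derived thiourea (9-amino-9-deoxy-epi-quinidine or 9-amino-9-deoxy-epi-quinine N'-[3,5-bis(trifluoromethyl)phenyl]thiourea, 20 mol%; pseudo-enantiomer chosen for the 3R hemiester), MTBE, −20 °C, 72 h
Reagents that add atoms: none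
Why: Proposed new method: catalyst-controlled desymmetrising alcoholysis of prochiral 3-hydroxy-3-methylglutaric anhydride by a complex alcohol used as the limiting partner; the thiourea binds one of the two enantiotopic anhydride carbonyls (the ring hydroxyl, unlike the methyl, can add a hydrogen bond to the catalyst and so tells the two faces apart) while the quinuclidine nitrogen acts as general base for the neopentyl primary OH of 9, which opens the pro-R acyl arm to give the 3R hemiester with no by-product, the tertiary OH being too hindered to react; the closest known reaction is the cinchona- or thiourea-catalysed desymmetrising methanolysis of 3-substituted glutaric anhydrides, not shown for this anhydride or for a hindered chiral alcohol.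

**Step 10**
Reactants: 15 (3R)-5-{[(7S,8R)-8-ethenyl-8-hydroxy-7,9-dimethyl-1,4-dioxaspiro[4.5]dec-9-en-7-yl]methoxy}-3-hydroxy-3-methyl-5-oxopentanoic acid; 16 (2Z)-3-iodobut-2-enoic acid
Product: 18 (2Z,4E)-5-[(1R,6S)-6-({[(3R)-4-carboxy-3-hydroxy-3-methylbutanoyl]oxy}methyl)-1-hydroxy-2,6-dimethyl-4-oxocyclohex-2-en-1-yl]-3-methylpenta-2,4-dienoic acid, via dioxolane-protected diacid 17 (not isolated)
Conditions: Pd(OAc)2 (10 mol%), n-Bu4NCl (1 equiv), NaHCO3 (4 equiv), DMF, 40 °C; then 1 M HCl, THF, rt, 1 h
Reagents that add atoms: water, O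
Why: Heck vinylation under phase-transfer (Jeffery) conditions, in which the alkenylpalladium keeps the Z geometry, adds to the terminal vinyl carbon and the single available β-hydride elimination gives the 4E alkene; dilute acid then hydrolyses the allylic ketal, and because O-8' is already acylated it cannot add to the freed enone.

**Compound list**
1 | methyl L-alaninate hydrochloride | C[C@H](N)C(=O)OC.Cl | starting material
2 | methyl 2-diazopropanoate | CC(=[N+]=[N-])C(=O)OC | intermediate
3 | 2-methylcyclopent-2-en-1-one | CC1=CCCC1=O | starting material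
4 | methyl (1R)-1,3-dimethyl-2-oxocyclohex-3-ene-1-carboxylate | CC1=CCC[C@@](C)(C(=O)OC)C1=O | intermediate
5 | methyl (1R)-1,3-dimethyl-2,5-dioxocyclohex-3-ene-1-carboxylate | CC1=CC(=O)C[C@@](C)(C(=O)OC)C1=O | intermediate
6 | methyl (7R)-7,9-dimethyl-8-oxo-1,4-dioxaspiro[4.5]dec-9-ene-7-carboxylate | CC1=CC2(OCCO2)C[C@@](C)(C(=O)OC)C1=O | intermediate
7 | vinylmagnesium bromide | C=C[Mg]Br | starting material
8 | methyl (7R,8R)-8-ethenyl-8-hydroxy-7,9-dimethyl-1,4-dioxaspiro[4.5]dec-9-ene-7-carboxylate | CC1=CC2(OCCO2)C[C@@](C)(C(=O)OC)[C@@]1(O)C=C | intermediate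
9 | (7S,8R)-8-ethenyl-7-(hydroxymethyl)-7,9-dimethyl-1,4-dioxaspiro[4.5]dec-9-en-8-ol | CC1=CC2(OCCO2)C[C@@](C)(CO)[C@@]1(O)C=C | intermediate
10 | ethyl acetate | CCOC(C)=O | starting material
11 | allylmagnesium bromide | C=CC[Mg]Br | starting material
12 | 4-methylhepta-1,6-dien-4-ol | C=CCC(C)(O)CC=C | intermediate
13 | 3-hydroxy-3-methylpentanedioic acid | CC(O)(CC(=O)O)CC(=O)O | intermediate
14 | 3-hydroxy-3-methylglutaric anhydride (4-hydroxy-4-methyloxane-2,6-dione) | CC1(O)CC(=O)OC(=O)C1 | intermediate
15 | (3R)-5-{[(7S,8R)-8-ethenyl-8-hydroxy-7,9-dimethyl-1,4-dioxaspiro[4.5]dec-9-en-7-yl]methoxy}-3-hydroxy-3-methyl-5-oxopentanoic acid | CC1=CC2(OCCO2)C[C@@](C)(COC(=O)C[C@](C)(O)CC(=O)O)[C@@]1(O)C=C | intermediate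
16 | (2Z)-3-iodobut-2-enoic acid | I/C(C)=C\C(=O)O | starting material
17 | (2Z,4E)-5-[(7S,8R)-7-({[(3R)-4-carboxy-3-hydroxy-3-methylbutanoyl]oxy}methyl)-8-hydroxy-7,9-dimethyl-1,4-dioxaspiro[4.5]dec-9-en-8-yl]-3-methylpenta-2,4-dienoic acid | CC1=CC2(OCCO2)C[C@@](C)(COC(=O)C[C@](C)(O)CC(=O)O)[C@@]1(O)/C=C/C(C)=C\C(=O)O | intermediate
18 | (2Z,4E)-5-[(1R,6S)-6-({[(3R)-4-carboxy-3-hydroxy-3-methylbutanoyl]oxy}methyl)-1-hydroxy-2,6-dimethyl-4-oxocyclohex-2-en-1-yl]-3-methylpenta-2,4-dienoic acid (CNP0183058.1) | CC1=CC(=O)C[C@@](C)(COC(=O)C[C@](C)(O)CC(=O)O)[C@@]1(O)/C=C/C(C)=C\C(=O)O | target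

**Count**
Total steps: 10. Longest linear sequence: 8 (steps 1–6, 9, 10); steps 7–8 are the side branch to the diacid.

**Three steps most likely to fail**

Step 2 (new ring expansion; risks are conjugate or dipolar addition to the enone, vinyl migration, low ee). The fallback sets out from 3 and comes back at 4. BF3·OEt2-promoted ring expansion of 3 with methyl diazoacetate (made from methyl glycinate hydrochloride as in step 1) gives racemic methyl 3-methyl-2-oxocyclohex-3-ene-1-carboxylate F1. Enantioselective C-methylation of F1 under chiral phase-transfer catalysis (MeI, N-spiro binaphthyl ammonium bromide, CsOH·H2O, toluene, −40 °C) then gives 4, so the quaternary centre is set in a separate alkylation.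

Step 5 (facial selectivity rests on ester chelation; without it the ester sits pseudo-axial and the wrong epimer is expected). The fallback sets out from 6 and comes back at 9. LiAlH4 reduces both ketone and ester of 6 to (7S)-7-(hydroxymethyl)-7,9-dimethyl-1,4-dioxaspiro[4.5]dec-9-en-8-ol F2 (both C8 epimers). MnO2 oxidises only the allylic secondary alcohol to (7S)-7-(hydroxymethyl)-7,9-dimethyl-1,4-dioxaspiro[4.5]dec-9-en-8-one F3. Excess 7 at −78 °C first forms the magnesium alkoxide, which chelates the ketone and directs vinyl anti to the pseudo-axial methyl, giving 9 directly.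

Step 9 (new desymmetrisation; risks are slow acylation of the neopentyl alcohol and low diastereoselectivity at the glutarate carbinol). The fallback sets out from 13 and 9 and comes back at 15. TMSCHN2 in MeOH/toluene converts 13 into dimethyl 3-hydroxy-3-methylpentanedioate F4. Pig liver esterase hydrolysis (pH 7 buffer), reported to give the S half ester, though the enantiomeric excess is uncertain from memory, gives (3S)-3-hydroxy-5-methoxy-3-methyl-5-oxopentanoic acid F5. EDC·HCl/DMAP coupling of F5 with 9 gives 1-{[(7S,8R)-8-ethenyl-8-hydroxy-7,9-dimethyl-1,4-dioxaspiro[4.5]dec-9-en-7-yl]methyl} 5-methyl (3R)-3-hydroxy-3-methylpentanedioate F6. Esterase (or Me3SnOH) cleavage of the unhindered methyl ester of F6 gives 15.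

**Further compounds**
F1 | step 2 | methyl 3-methyl-2-oxocyclohex-3-ene-1-carboxylate (racemic) | COC(=O)C1CCC=C(C)C1=O
F2 | step 5 | (7S)-7-(hydroxymethyl)-7,9-dimethyl-1,4-dioxaspiro[4.5]dec-9-en-8-ol (both C8 epimers) | CC1=CC2(OCCO2)C[C@@](C)(CO)C1O
F3 | step 5 | (7S)-7-(hydroxymethyl)-7,9-dimethyl-1,4-dioxaspiro[4.5]dec-9-en-8-one | CC1=CC2(OCCO2)C[C@@](C)(CO)C1=O
F4 | step 9 | dimethyl 3-hydroxy-3-methylpentanedioate | COC(=O)CC(C)(O)CC(=O)OC
F5 | step 9 | (3S)-3-hydroxy-5-methoxy-3-methyl-5-oxopentanoic acid | OC(=O)C[C@](C)(O)CC(=O)OC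
F6 | step 9 | 1-{[(7S,8R)-8-ethenyl-8-hydroxy-7,9-dimethyl-1,4-dioxaspiro[4.5]dec-9-en-7-yl]methyl} 5-methyl (3R)-3-hydroxy-3-methylpentanedioate | CC1=CC2(OCCO2)C[C@@](C)(COC(=O)C[C@](C)(O)CC(=O)OC)[C@@]1(O)C=C
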